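(The earlier runs and the new flask come from a simulation from invented constants; scatter was added.)

Keep count of the coupling partner in these flasks as well as of the clock.

in all of them: coupling partner 2.25 M; catalyst 1.5 mM
- alder: starting material 2.1 M; temperature 15 °C; run made earlier
- ash: starting material 2.1 M; temperature 65 °C; run made earlier
- Friday's: starting material 1.5 M; temperature 50 °C; time 50 min
- Wednesday's: starting material 1.5 M; temperature 20 °C; time 50 min
- Sunday's: starting material 1.5 M; temperature 80 °C; time 50 min
- Saturday's: starting material 1.5 M; temperature 110 °C; time 50 min

| run | time / min | target / % | starting material / % |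
|---|---|---|---|
| alder | 30.0 | 3.6 | 25.0 |
| alder | 60.0 | 8.4 | 13.1 |
| alder | 120 | 18.4 | 10.0 |
| alder | 150 | 22.1 | 9.3 |
| alder | 180 | 26.1 | 9.1 |
| alder | 240 | 31.7 | 8.5 |
| ash | 3.00 | 4.6 | 37.1 |
| ash | 6.00 | 9.4 | 35.4 |
| ash | 10.0 | 14.6 | 33.1 |
| ash | 12.0 | 16.3 | 32.7 |
| ash | 15.0 | 18.6 | 31.1 |
| ash | 20.0 | 23.6 | 29.8 |

(scatter of a reading: 0.3 percentage points)



* which flask leads in amount of target, in percent of the starting material charged ("all alike" within 1.5 percentage points) (Friday's / Wednesday's / Sunday's / Saturday's / all alike)
* how much target is there at the end, in percent of the starting material charged: Friday's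
* how much target is there at the end, in percent of the starting material charged: Wednesday's
* how much target is there at the end, in percent of the starting material charged: Sunday's
* how much target is there at the end, in percent of the starting material charged: Saturday's

What you will find in them I read from the earlier runs: in the ash run after 20.0 min the readings show 29.8% starting material and 23.6% target, so 46.6% of the charge sits in a pool neither reading sees, and I take the target to grow out of that pool. Divide the target's rate by the pool and you have κ, which I take to be proportional to the coupling partner concentration, a pseudo-first-order constant whose fall reads the partner's fall. In the ash run κ goes from 0.0258 min⁻¹ in the early readings to 0.0187 min⁻¹ in the late ones, so about 0.566 M of partner went while the target gained 0.217 M. That gives 2.60 moles of partner gone per mole of target made, the spend ratio s, a reading with the scatter on it.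

The same reckoning on the alder run reads 1.97, lower than the ash run, a lean within the scatter. A flask spending at the ash ratio to the end has partner for 57.6% of target, and I expect Sunday's and Saturday's to stay under that.

The forecast says “so the hottest flask leads”, with 10% for Wednesday's, 33% for Friday's, 58% for Sunday's and 70% for Saturday's, the last higher than my ceiling.

The flasks give 10.3% for Wednesday's, 32.8% for Friday's, 40.8% for Sunday's and 30.4% for Saturday's, so Sunday's leads.

    starting material + catalyst ⇌ catalyst + intermediate (K = 2.40, k = 7.20 M⁻¹ s⁻¹, Ea = 54.0 kJ mol⁻¹, ΔH = −25.0 kJ mol⁻¹)
    coupling partner + catalyst + intermediate → catalyst + target (k = 0.0800 M⁻² s⁻¹, Ea = 41.0 kJ mol⁻¹)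
    2 coupling partner → homo dimer (k = 3.50 × 10⁻⁵ M⁻¹ s⁻¹, Ea = 65.0 kJ mol⁻¹)
    (constants at 50 °C)

Sunday's has not come to rest: up to 50 min it has spent 3.18 moles of coupling partner per mole of target, and its 14% of partner still unbound would pay for 20.3% of target at one to one. Ten times the time adds 14 percentage points, reaching 55.1%, lower than the ceiling. Saturday's has spent 4.84 moles per mole, and its 1.8% of partner would pay for 2.75%; the same wait adds 2.5 points, reaching 32.9%.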